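## Retrosynthetic overview

1. The γ-lactam is opened at N–C(=O) and the N–H is traced back to an N-tert-butylsulfinyl group. This leaves an acyclic β-sulfinamido ester.
2. Key disconnection: the C3–C1' bond. It is made by an intermolecular Mannich reaction between the (S)-tert-butanesulfinyl aldimine of ethyl 2-formyl-3-methoxybenzoate and the vinylogous acid 3-hydroxy-5-methyl-6,6-diprenylcyclohexa-2,4-dien-1-one. The auxiliary sets C3.
3. The aldimine comes from 3-methoxy-2-methylbenzoic acid by esterification, benzylic bromination, amine-oxide oxidation and condensation.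
4. The dienone comes from 5-methylcyclohexane-1,3-dione by enol ether formation, two Stork–Danheiser α'-prenylations, γ,δ-dehydrogenation (silyl dienol ether, DDQ) and hydrolysis.
5. Ring order: the arene and the carbocycle are bought intact. The lactam is the only ring formed, and it is closed after the key C–C bond.

Assumption: CIP analysis of the SMILES (N > dienone C > aryl C > H) gives (R) at C3, and the dione unit is drawn throughout as the enol tautomer of the target SMILES.

## Route

Step 1
Reactants: 1 3-methoxy-2-methylbenzoic acid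
Product: 2 ethyl 3-methoxy-2-methylbenzoate
Conditions: EtOH, H2SO4 (cat.), reflux, 16 h
Reagents that add atoms: ethanol, CCO
Why: Fischer esterification; the ethyl ester is chosen so that ester exchange with Ti(OEt)4 in step 4 is degenerate.

Step 2
Reactants: 2 ethyl 3-methoxy-2-methylbenzoate
Product: 3 ethyl 2-(bromomethyl)-3-methoxybenzoate
Conditions: NBS (1.05 equiv), AIBN (5 mol %), PhCF3, 85 °C
Reagents that add atoms: N-bromosuccinimide, O=C1CCC(=O)N1Br
Why: Wohl–Ziegler radical bromination of the only benzylic C–H position; the non-polar radical medium and the deactivating ester suppress ring bromination.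

Step 3
Reactants: 3 ethyl 2-(bromomethyl)-3-methoxybenzoate
Product: 5 ethyl 2-formyl-3-methoxybenzoate, via alkoxymorpholinium bromide 4 (not isolated)
Conditions: N-methylmorpholine N-oxide (3 equiv), 4 Å MS, MeCN, rt
Reagents that add atoms: N-methylmorpholine N-oxide, C[N+]1([O-])CCOCC1
Why: Amine-oxide (Kornblum-type) oxidation, in which SN2 attack of the N-oxide oxygen is followed by base-induced N–O fragmentation to the aldehyde at room temperature, where lactonisation to the phthalide is slow.

Step 4
Reactants: 5 ethyl 2-formyl-3-methoxybenzoate; 6 (S)-2-methylpropane-2-sulfinamide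
Product: 7 ethyl 2-[(E)-{[(S)-tert-butylsulfinyl]imino}methyl]-3-methoxybenzoate
Conditions: Ti(OEt)4 (2 equiv), THF, 50 °C
Reagents that add atoms: none
Why: Ellman condensation; Ti(OEt)4 is both Lewis acid and water scavenger, is strong enough for a 2,6-disubstituted benzaldehyde, and leaves the sulfur configuration untouched.

Step 5
Reactants: 8 5-methylcyclohexane-1,3-dione
Product: 9 racemic 3-ethoxy-5-methylcyclohex-2-en-1-one
Conditions: EtOH, TsOH (cat.), toluene, Dean–Stark, reflux
Reagents that add atoms: ethanol, CCO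
Why: Acid-catalysed enol etherification of a symmetric cyclic 1,3-dione gives a single vinylogous ester.

Step 6
Reactants: 9 racemic 3-ethoxy-5-methylcyclohex-2-en-1-one; 10 prenyl bromide (1-bromo-3-methylbut-2-ene)
Product: 12 racemic 3-ethoxy-5-methyl-6-(3-methylbut-2-en-1-yl)cyclohex-2-en-1-one (mainly trans), via lithium enolate 11 (not isolated)
Conditions: LiN(iPr)2 (commercial solution, 1.1 equiv), THF, −78 °C; 10 (1.2 equiv), −78 °C to rt
Reagents that add atoms: none
Why: Stork–Danheiser kinetic α'-deprotonation of the vinylogous ester followed by SN2 alkylation with a reactive allylic bromide; the new stereocentre is inconsequential because it becomes a non-stereogenic quaternary carbon in step 7.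

Step 7
Reactants: 12 racemic 3-ethoxy-5-methyl-6-(3-methylbut-2-en-1-yl)cyclohex-2-en-1-one; 10 prenyl bromide
Product: 14 racemic 3-ethoxy-5-methyl-6,6-bis(3-methylbut-2-en-1-yl)cyclohex-2-en-1-one, via lithium enolate 13 (not isolated)
Conditions: LiN(iPr)2 (1.3 equiv), THF/DMPU 5:1, −78 to −20 °C; 10 (2 equiv), −78 °C to rt
Reagents that add atoms: none
Why: Second Stork–Danheiser α'-alkylation; the axial C6–H of the trans isomer is removed kinetically and the tetrasubstituted enolate is quaternised by prenyl bromide.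

Step 8
Reactants: 14 racemic 3-ethoxy-5-methyl-6,6-bis(3-methylbut-2-en-1-yl)cyclohex-2-en-1-one
Product: 15 racemic tert-butyl{[3-ethoxy-5-methyl-6,6-bis(3-methylbut-2-en-1-yl)cyclohexa-1,3-dien-1-yl]oxy}dimethylsilane
Conditions: TBSOTf (1.3 equiv), Et3N (2 equiv), CH2Cl2, 0 °C
Reagents that add atoms: tert-butyldimethylsilyl triflate, CC(C)(C)[Si](C)(C)OS(=O)(=O)C(F)(F)F
Why: Soft enolisation; O-silylation gives an oxygen-stabilised allyl cation, and because the α' carbon is quaternary, Et3N can only remove a γ proton (C4–H), so one linear silyl dienol ether forms.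

Step 9
Reactants: 15 racemic silyl dienol ether
Product: 16 3-ethoxy-5-methyl-6,6-bis(3-methylbut-2-en-1-yl)cyclohexa-2,4-dien-1-one
Conditions: DDQ (1.1 equiv), 2,6-lutidine (1.5 equiv), CH2Cl2, 0 °C, 30 min
Reagents that add atoms: none
Why: DDQ dehydrogenation of a dienol ether by hydride abstraction from the tertiary allylic C5–H and desilylation; the doubly oxygenated diene is oxidised far faster than the isolated prenyl alkenes, and the last racemic centre is erased.

Step 10
Reactants: 16 3-ethoxy-5-methyl-6,6-bis(3-methylbut-2-en-1-yl)cyclohexa-2,4-dien-1-one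
Product: 18 3-hydroxy-5-methyl-6,6-bis(3-methylbut-2-en-1-yl)cyclohexa-2,4-dien-1-one, via sodium enolate 17 (not isolated)
Conditions: NaOH (2 M aq, 5 equiv), THF/EtOH, 40 °C; cold 1 M HCl to pH 3
Reagents that add atoms: sodium hydroxide, [Na+].[OH-]
Why: Saponification of the vinylogous ester by addition–elimination at C3; basic conditions avoid acid-induced cyclisation of prenyl onto the enol, and 40 °C is too cool for Cope or retro-Claisen aromatisation.

Step 11
Reactants: 7 ethyl 2-[(E)-{[(S)-tert-butylsulfinyl]imino}methyl]-3-methoxybenzoate; 18 3-hydroxy-5-methyl-6,6-bis(3-methylbut-2-en-1-yl)cyclohexa-2,4-dien-1-one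
Product: 19 ethyl 2-[(R)-{[(S)-tert-butylsulfinyl]amino}[2-hydroxy-4-methyl-5,5-bis(3-methylbut-2-en-1-yl)-6-oxocyclohexa-1,3-dien-1-yl]methyl]-3-methoxybenzoate
Conditions: 18 (1.1 equiv), CH2Cl2 (0.5 M), 4 Å MS, 0 °C to rt, 24–48 h; silica chromatography to a single diastereomer
Reagents that add atoms: none
Why: Intermolecular Mannich reaction in which the vinylogous acid (pKa about 5) activates the sulfinimine by hydrogen bonding and its C2 attacks the Si face, which the tert-butyl group leaves open in the s-cis C=N–S=O conformer of the (S)-sulfinyl imine (open, non-chelated model); this sets C(R), and the minor diastereomer is removed on silica.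

Step 12
Reactants: 19 Mannich adduct
Product: 21 (3R)-2-[(S)-tert-butylsulfinyl]-3-[2-hydroxy-4-methyl-5,5-bis(3-methylbut-2-en-1-yl)-6-oxocyclohexa-1,3-dien-1-yl]-4-methoxy-2,3-dihydro-1H-isoindol-1-one, via dipotassium salt 20 (not isolated)
Conditions: KN(SiMe3)2 (2.1 equiv), THF, −78 to 0 °C; sat. aq NH4Cl
Reagents that add atoms: none
Why: Intramolecular aminolysis (5-exo-trig lactamisation) of the ortho ester by the sulfinamide anion; in the enolate/amide dianion neither retro-Mannich cleavage nor E1cB loss of nitrogen is possible, so C3 is not scrambled.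

Step 13
Reactants: 21 N-sulfinyl lactam
Product: 22 (3R)-3-[2-hydroxy-4-methyl-5,5-bis(3-methylbut-2-en-1-yl)-6-oxocyclohexa-1,3-dien-1-yl]-4-methoxy-2,3-dihydro-1H-isoindol-1-one (target)
Conditions: HCl (1.25 M in MeOH, 1.5 equiv), CH2Cl2/MeOH, 0 °C, 15 min; sat. aq NaHCO3; product kept neutral and below 40 °C
Reagents that add atoms: none
Why: Acid-catalysed methanolysis of the activated N-acyl sulfinamide S–N bond; it is fast enough at 0 °C that the prenyl groups, the hindered enol and the C3 centre (no bond to it is touched) are unaffected.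

## Compound list

1 | 3-methoxy-2-methylbenzoic acid | COc1cccc(C(=O)O)c1C | starting material
2 | ethyl 3-methoxy-2-methylbenzoate | CCOC(=O)c1cccc(OC)c1C | intermediate
3 | ethyl 2-(bromomethyl)-3-methoxybenzoate | CCOC(=O)c1cccc(OC)c1CBr | intermediate
4 | 4-{[2-(ethoxycarbonyl)-6-methoxyphenyl]methoxy}-4-methylmorpholin-4-ium bromide (not isolated) | CCOC(=O)c1cccc(OC)c1CO[N+]1(C)CCOCC1.[Br-] | intermediate
5 | ethyl 2-formyl-3-methoxybenzoate | CCOC(=O)c1cccc(OC)c1C=O | intermediate
6 | (S)-2-methylpropane-2-sulfinamide | CC(C)(C)[S@](=O)N | starting material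
7 | ethyl 2-[(E)-{[(S)-tert-butylsulfinyl]imino}methyl]-3-methoxybenzoate | CCOC(=O)c1cccc(OC)c1/C=N/[S@@](=O)C(C)(C)C | intermediate
8 | 5-methylcyclohexane-1,3-dione | CC1CC(=O)CC(=O)C1 | starting material
9 | 3-ethoxy-5-methylcyclohex-2-en-1-one (racemic) | CCOC1=CC(=O)CC(C)C1 | intermediate
10 | prenyl bromide (1-bromo-3-methylbut-2-ene) | CC(C)=CCBr | starting material
11 | lithium 5-ethoxy-3-methylcyclohexa-1,5-dien-1-olate (racemic, not isolated) | CCOC1=CC([O-])=CC(C)C1.[Li+] | intermediate
12 | 3-ethoxy-5-methyl-6-(3-methylbut-2-en-1-yl)cyclohex-2-en-1-one (racemic, mainly trans) | CCOC1=CC(=O)C(CC=C(C)C)C(C)C1 | intermediate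
13 | lithium 5-ethoxy-3-methyl-2-(3-methylbut-2-en-1-yl)cyclohexa-1,5-dien-1-olate (racemic, not isolated) | CCOC1=CC([O-])=C(CC=C(C)C)C(C)C1.[Li+] | intermediate
14 | 3-ethoxy-5-methyl-6,6-bis(3-methylbut-2-en-1-yl)cyclohex-2-en-1-one (racemic) | CCOC1=CC(=O)C(CC=C(C)C)(CC=C(C)C)C(C)C1 | intermediate
15 | tert-butyl{[3-ethoxy-5-methyl-6,6-bis(3-methylbut-2-en-1-yl)cyclohexa-1,3-dien-1-yl]oxy}dimethylsilane (racemic) | CCOC1=CC(C)C(CC=C(C)C)(CC=C(C)C)C(O[Si](C)(C)C(C)(C)C)=C1 | intermediate
16 | 3-ethoxy-5-methyl-6,6-bis(3-methylbut-2-en-1-yl)cyclohexa-2,4-dien-1-one | CCOC1=CC(=O)C(CC=C(C)C)(CC=C(C)C)C(C)=C1 | intermediate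
17 | sodium 5-methyl-4,4-bis(3-methylbut-2-en-1-yl)-3-oxocyclohexa-1,5-dien-1-olate (not isolated) | CC1=CC([O-])=CC(=O)C1(CC=C(C)C)CC=C(C)C.[Na+] | intermediate
18 | 3-hydroxy-5-methyl-6,6-bis(3-methylbut-2-en-1-yl)cyclohexa-2,4-dien-1-one | CC1=CC(O)=CC(=O)C1(CC=C(C)C)CC=C(C)C | intermediate
19 | ethyl 2-[(R)-{[(S)-tert-butylsulfinyl]amino}[2-hydroxy-4-methyl-5,5-bis(3-methylbut-2-en-1-yl)-6-oxocyclohexa-1,3-dien-1-yl]methyl]-3-methoxybenzoate | CCOC(=O)c1cccc(OC)c1[C@H](C1=C(O)C=C(C)C(CC=C(C)C)(CC=C(C)C)C1=O)N[S@@](=O)C(C)(C)C | intermediate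
20 | dipotassium salt (enolate and sulfinamide N-anion) of 19 (not isolated) | CCOC(=O)c1cccc(OC)c1[C@H](C1=C([O-])C=C(C)C(CC=C(C)C)(CC=C(C)C)C1=O)[N-][S@@](=O)C(C)(C)C.[K+].[K+] | intermediate
21 | (3R)-2-[(S)-tert-butylsulfinyl]-3-[2-hydroxy-4-methyl-5,5-bis(3-methylbut-2-en-1-yl)-6-oxocyclohexa-1,3-dien-1-yl]-4-methoxy-2,3-dihydro-1H-isoindol-1-one | COc1cccc2c1[C@H](C1=C(O)C=C(C)C(CC=C(C)C)(CC=C(C)C)C1=O)N([S@@](=O)C(C)(C)C)C2=O | intermediate
22 | (3R)-3-[2-hydroxy-4-methyl-5,5-bis(3-methylbut-2-en-1-yl)-6-oxocyclohexa-1,3-dien-1-yl]-4-methoxy-2,3-dihydro-1H-isoindol-1-one | COc1cccc2c1[C@H](C1=C(O)C=C(C)C(CC=C(C)C)(CC=C(C)C)C1=O)NC2=O | target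

## Summary

Total step count: 13.
Longest linear sequence: 9 steps (steps 5–13, from 5-methylcyclohexane-1,3-dione). The aryl branch contributes 4 steps before the convergence at step 11.

## Three steps most likely to fail

**Step 11 (Mannich reaction).** A strongly stabilised nucleophile meets a hindered 2,6-disubstituted sulfinimine. The addition may be slow or reversible, and the diastereomer ratio may be modest.

The fallback sets out from 5 and 18 and comes back to the route at 22.
- Aldehyde ester 5 is stirred with NH3 in MeOH at rt. This gives racemic 3-hydroxy-4-methoxy-2,3-dihydro-1H-isoindol-1-one F1.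
- F1 and 18 are combined in toluene over 4 Å MS at 0 °C with 5–10 mol % of the chiral phosphoric acid (R)-TRIP, which is (R)-3,3'-bis(2,4,6-triisopropylphenyl)-1,1'-binaphthyl-2,2'-diyl hydrogen phosphate. The antipode is used if the sense of induction turns out reversed.
- The acid dehydrates F1 to the transient cyclic N-acylimine 4-methoxy-1H-isoindol-1-one F2.
- The phosphate binds F2 and the enol O–H of 18 at the same time. A catalytic enantioselective Mannich addition then gives 22 directly, with the lactam already in place.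
- The enantiomeric excess is raised by recrystallisation.

**Step 9 (DDQ dehydrogenation).** DDQ may form adducts with the very electron-rich diene instead of abstracting hydride.

The fallback sets out from 14 and comes back to the route at 18.
- 14 is saponified (2 M NaOH, THF/EtOH, 50 °C, then cold dilute HCl). This gives racemic 5-methyl-4,4-bis(3-methylbut-2-en-1-yl)cyclohexane-1,3-dione F3.
- Two equivalents of LiN(iPr)2 in THF/DMPU give the dilithium dienediolate F4. Its last-formed and most reactive carbon is C6, the only free α' position.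
- PhSeCl at −78 °C gives 5-methyl-4,4-bis(3-methylbut-2-en-1-yl)-6-(phenylselanyl)cyclohexane-1,3-dione F5. Selenium enters anti to the methyl group and is therefore syn to H5.
- H2O2/pyridine in CH2Cl2 at 0 °C gives the selenoxide F6. It undergoes syn-elimination below room temperature and gives 18 without any enol ether hydrolysis.

**Step 12 (lactamisation with the sulfinyl group still on nitrogen).** The bulky, delocalised sulfinamide anion may attack the ester only slowly.

The fallback sets out from 19 and comes back to the route at 22, leaving out 21.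
- HCl (4 M in dioxane, 3 equiv) in EtOH at 0 °C removes the auxiliary first. This gives (R)-[2-(ethoxycarbonyl)-6-methoxyphenyl][2-hydroxy-4-methyl-5,5-bis(3-methylbut-2-en-1-yl)-6-oxocyclohexa-1,3-dien-1-yl]methanaminium chloride F7.
- Et3N in CH2Cl2 at 0 °C liberates ethyl 2-{(R)-amino[2-hydroxy-4-methyl-5,5-bis(3-methylbut-2-en-1-yl)-6-oxocyclohexa-1,3-dien-1-yl]methyl}-3-methoxybenzoate F8.
- The unhindered primary amine of F8 closes spontaneously onto the ortho ester.
- The operation is kept cold and short, because the free Mannich base can lose ammonia or undergo retro-Mannich cleavage.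

## Further compounds

F1 | step 11 | 3-hydroxy-4-methoxy-2,3-dihydro-1H-isoindol-1-one (racemic) | COc1cccc2c1C(O)NC2=O
F2 | step 11 | 4-methoxy-1H-isoindol-1-one (transient N-acylimine) | COc1cccc2c1C=NC2=O
F3 | step 9 | 5-methyl-4,4-bis(3-methylbut-2-en-1-yl)cyclohexane-1,3-dione (racemic) | CC1CC(=O)CC(=O)C1(CC=C(C)C)CC=C(C)C
F4 | step 9 | dilithium 5-methyl-4,4-bis(3-methylbut-2-en-1-yl)cyclohexa-2,6-diene-1,3-diolate (racemic) | CC1C=C([O-])C=C([O-])C1(CC=C(C)C)CC=C(C)C.[Li+].[Li+]
F5 | step 9 | 5-methyl-4,4-bis(3-methylbut-2-en-1-yl)-6-(phenylselanyl)cyclohexane-1,3-dione (racemic, Se trans to methyl) | CC1C([Se]c2ccccc2)C(=O)CC(=O)C1(CC=C(C)C)CC=C(C)C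
F6 | step 9 | 5-methyl-4,4-bis(3-methylbut-2-en-1-yl)-6-(phenylseleninyl)cyclohexane-1,3-dione | CC1C([Se](=O)c2ccccc2)C(=O)CC(=O)C1(CC=C(C)C)CC=C(C)C
F7 | step 12 | (R)-[2-(ethoxycarbonyl)-6-methoxyphenyl][2-hydroxy-4-methyl-5,5-bis(3-methylbut-2-en-1-yl)-6-oxocyclohexa-1,3-dien-1-yl]methanaminium chloride | CCOC(=O)c1cccc(OC)c1[C@H](C1=C(O)C=C(C)C(CC=C(C)C)(CC=C(C)C)C1=O)[NH3+].[Cl-]
F8 | step 12 | ethyl 2-{(R)-amino[2-hydroxy-4-methyl-5,5-bis(3-methylbut-2-en-1-yl)-6-oxocyclohexa-1,3-dien-1-yl]methyl}-3-methoxybenzoate | CCOC(=O)c1cccc(OC)c1[C@H](C1=C(O)C=C(C)C(CC=C(C)C)(CC=C(C)C)C1=O)N
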